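The pitfall was the 2.00 equiv of reagent. It reads like a surplus, yet reagent also decays by itself.

| flask | substrate | partner | reagent | time | remark |
|---|---|---|---|---|---|
| noon | 0.25 M (fed, over 2.5 h) | 1.10 equiv | 2.00 equiv | 4.0 h | all else is in the flask from the start; the feed brings no volume worth counting |
| winter | 0.25 M | 1.10 equiv | 2.00 equiv (fed, over 2.5 h) | 4.0 h | all else is in the flask from the start; the feed brings no volume worth counting |
| dusk | 0.25 M | 1.10 equiv | 2.00 equiv | 4.0 h | everything together at the start |

* the best flask by share of target in target plus homo product; "all alike" if 1.5 percentage points covers them all (noon / winter / dusk / all alike)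
* share of target in target plus homo product at the end, noon
* share of target in target plus homo product at the end, winter
* share of target in target plus homo product at the end, dusk

- in percentages every species weighs as the substrate in it: one homo product counts as two
- a doubled species enters its step squared and goes two at a time
- run time (noon): 4.0 h

    reagent + partner → second intermediate (k1 = 6.3 × 10⁻⁴ M⁻¹ s⁻¹)
    2 open intermediate → homo product (k2 = 0.0014 M⁻¹ s⁻¹)
    substrate + reagent → open intermediate (k3 = 0.0035 M⁻¹ s⁻¹)
    reagent → decomposed reagent (k4 = 5.4 × 10⁻⁴ s⁻¹)
    open intermediate + second intermediate → target (k5 = 0.0019 M⁻¹ s⁻¹)
    substrate ⇌ dormant form (K6 = 0.90, k6 = 0.017 s⁻¹)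

I kept the books on reagent, starting with noon, which holds 0.500 M from the start. With partner held near its charge, the loss of reagent is pseudo-first-order:

λ = k4 + k1[partner] = 7.13 × 10⁻⁴ s⁻¹, lifetime 0.389 h

That lifetime is shorter than the feed of 2.5 h, so in noon reagent meets a pool of substrate that is still small. The forward step to the dormant form has a half-life of 0.680 min, far shorter than that lifetime, so I took the free part of the pool as 0.526.

The ledger for noon had these entries:

to decay: k4[reagent]₀/λ = 0.379 M

to partner: k1[partner][reagent]₀/λ = 0.121 M

to substrate: k3·f·(feed rate)·[reagent]₀/λ² = 0.0503 M

The first two entries already close the books, so the third is an overdraft that I did not debit, and the ledger is rough. I carried the claim ratio, the moles of reagent taken by partner per mole taken by substrate: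

2.41

In dusk and winter, the ratio of the two rates at the start, with partner and the substrate pool at their charges, is 0.376. Both charges fall as reagent acts, so this is a start value. The noon ratio is higher than this start value, though the noon ratio covers the whole ledger. Second intermediate should therefore outnumber open intermediate in noon and trail it in dusk and winter, so I chose noon.

The forecast also chose noon, with 77% for noon, 32% for winter and 34% for dusk, because "reagent decays before most substrate arrives". For noon it has about 0.04 M of open intermediate formed, where I had 0.0503 M, against about 0.09 M of second intermediate, where I had 0.121 M.

The simulation gave noon, with 79.6% for noon, 31.9% for winter and 33.5% for dusk. After 4.00 h, noon held 0.369 M of decomposed reagent, with 0.0962 M taken by partner and 0.0348 M by substrate, a read ratio of 2.76 beside the claim ratio of 2.41. For the neighbouring noon flask with 1.0 M of substrate, the claim ratio reckons to 4.17. That flask ended at 92.8%, with a read ratio of 3.91.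

Its constants are made up, and the outcome is calculated.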